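## Structural features

The target is a biflavonoid made of two C15 units. Unit 1 is a flavone: benzo ring A with 5-OH and 7-OMe, pyranone ring C, and a 4'-methoxyphenyl ring B on C2. Unit 2 is a (2R)-flavanone of the naringenin type: ring A with 5''-OH and 7''-OH, dihydropyranone ring C, and a 4'''-hydroxyphenyl ring B on C2''.

The units are joined by one sp2–sp2 bond from C3 of unit 1 to C6'' of unit 2. This bond has four ortho substituents (the C2 aryl and C4 carbonyl on one side, the C5'' and C7'' oxygens on the other), so it is hindered and rotation about it is restricted.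

The only stereocentre is C2'' (R). It is benzylic, bonded to O1'' and β to the C4'' ketone. Reading the SMILES, the configuration is opposite to the 2S sense of flavanones formed by chalcone isomerase.

C2'' is the fragile point. Deprotonation at C3'' opens ring C of unit 2 by E1cB loss of the O1'' phenoxide, helped by the 4'''-oxygen. Reclosure racemises C2'', and reclosure through the C5'' oxygen would move the link from C6'' to C8''.

Four phenols (two of them hydrogen-bonded to a carbonyl) must be told apart from two methyl ethers. The two pyranone rings sit at different oxidation levels.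

The real difficulty is a conflict: the hindered C3–C6'' bond calls for base and heat, and the C2'' centre tolerates neither. The C6''/C8'' regiochemistry must also be held.

The key step exploits the fact that C2'' is the β-carbon of the C4'' ketone. In the chromone form of unit 2, C2''=C3'' is an unsubstituted enone, while C2=C3 of unit 1 is tetrasubstituted and inert. The route in one sentence: enantioselective 1,4-addition of an arylboron reagent to C2'' of an achiral, fully aromatic 3-(chromon-6-yl)flavone. This sentence does not fit a coupling of a finished flavanone or a chalcone ring closure.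

## Logic of the disconnections

13 to 12: the four O–benzyl bonds are cut. Benzyl is chosen because it comes off by neutral hydrogenolysis, the one deprotection that cannot open ring C of unit 2. The gain is that every phenol is masked by one group type through the route. The forward step must leave the C4'' ketone and the benzylic C2''–O1'' bond alone.

12 to 10 and 11 (key disconnection): the C2''–C1''' bond is cut, which removes ring B of unit 2 and returns ring C of unit 2 to a chromone. The cut is made here because the stereocentre is the β-carbon of an enone and because 10 has no stereocentre to lose. 10 therefore survives the forcing conditions needed for the hindered bond, and its C6'' link cannot migrate because a chromone does not open and reclose the way a flavanone does. The gain is the loss of the only stereocentre and one aryl ring, leaving a flat bichromone. The forward step must deliver the aryl group to one face of C2'' under catalyst control, in a non-basic medium, and only to unit 2.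

10 to 4 and 9: the C3–C6'' biaryl bond is cut. Both partners are achiral and aromatic, so base and heat are harmless here. The gain is two fragments of similar size, each from a purchasable chromone. The forward step must join two carbons that each carry two ortho substituents.

9 to 8, 7, 6 and 5: the C6''–B bond, the 5''-O–benzyl bond, the C6''–I bond and the 7''-O–benzyl bond are cut in turn. Iodine is placed while the 5''-OH is free, because that hydroxyl directs the electrophile to its only ortho position, C6''. The forward steps must keep the 2,3-unsubstituted chromone away from hydroxide and strong nucleophiles.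

4 to 2 and 1: the C3–I bond and the 5-O–benzyl bond are cut. C3–H is the only vinylic hydrogen of the flavone and lies α to the carbonyl, so it can be removed by an amide base. The forward step must metalate C3 without touching ring A or the benzyl CH2.

## Other disconnections considered

Alternative 1: This is the first plan that comes to mind. The C3–C6'' bond is cut with the flavanone already complete. Suzuki–Miyaura coupling of 4 with the 6''-boryl flavanone A1 would give 12 directly. The chosen plan is preferred on mechanistic grounds: A1 would carry C2'' through a tetra-ortho coupling that needs base and heat, and deprotonation at C3'' followed by E1cB ring opening and reclosure is expected to erode the configuration. A1 would also need its own asymmetric synthesis in the unnatural 2R series and a regioselective C6'' functionalisation on a chiral substrate. The chosen plan forms the same bond on achiral aromatic partners and sets C2'' afterwards.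

Alternative 2: The O1''–C2'' bond is cut, giving chalcone A2. The forward key step would be an enantioselective intramolecular oxa-Michael closure by a chiral base or thiourea, or by chalcone isomerase. The ground for rejection is structural: A2 has two non-equivalent ortho hydroxyls, so closure can give 13 or the C8''-linked isomer A3, and the closure is reversible. 2'-Hydroxychalcones without an activating group on the α-carbon are weak substrates for chiral catalysts, and the enzyme delivers the 2S series. Neither regiochemistry nor configuration would be secured by that step.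

Alternative 3: The C3–C6'' bond is cut with reversed polarity. Both carbons are nucleophilic by nature: C3 as the central carbon of the 1,3-diketone A5, and C6'' as a phloroglucinol carbon. The forward key step would be a Pinhey arylation of A5 by the aryllead triacetate A4 (tetravalent lead), followed by cyclodehydration to the 3-arylflavone A6. This solves only the hindered bond. The flavanone would then have to be built on the locally symmetric ring of A6 by acylation, chalcone formation and closure, which brings back both problems of Alternative 2. It also needs stoichiometric lead, the free phenol of A5 can compete for the aryl group, and the sequence is longer.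

Key step: step 8

Assumption: the C3–C6'' axis has no descriptor in the target, so it is treated as stereochemically undefined; rotamers or atropisomers about this bond in 10, 12 and 13 are each taken as one compound. Compounds 1, 5 and 11 are taken as purchasable.

## Route

Step 1
Reactants: 1 5-hydroxy-7-methoxy-2-(4-methoxyphenyl)-4H-chromen-4-one
Product: 2 5-(benzyloxy)-7-methoxy-2-(4-methoxyphenyl)-4H-chromen-4-one
Conditions: BnBr (1.5 equiv), K2CO3 (3 equiv), KI (cat.), DMF, 70 °C
Reagents that add atoms: benzyl bromide, BrCc1ccccc1
Why: Williamson etherification; the 5-OH is the only acidic site and its hydrogen bond to C4=O is overcome by heat in DMF.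

Step 2
Reactants: 2 5-(benzyloxy)-7-methoxy-2-(4-methoxyphenyl)-4H-chromen-4-one
Product: 4 5-(benzyloxy)-3-iodo-7-methoxy-2-(4-methoxyphenyl)-4H-chromen-4-one, via 3-lithioflavone 3 (not isolated)
Conditions: LiN(iPr)2 (commercial solution, 1.3 equiv), THF, −78 °C; then I2 (1.5 equiv), THF, −78 °C to rt
Reagents that add atoms: iodine, II; lithium diisopropylamide, [Li+].CC(C)[N-]C(C)C (supplies the lithium of 3 only)
Why: Carbonyl-directed deprotonation of the vinylic C3–H of a flavone followed by iodinolysis of the C–Li bond; C2 is blocked by the aryl group, and at −78 °C the hindered amide should not touch the ring A hydrogens or the benzyl CH2.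

Step 3
Reactants: 5 5,7-dihydroxy-4H-chromen-4-one
Product: 6 7-(benzyloxy)-5-hydroxy-4H-chromen-4-one
Conditions: BnBr (1.05 equiv), K2CO3 (1.2 equiv), acetone, reflux
Reagents that add atoms: benzyl bromide, BrCc1ccccc1
Why: Selective Williamson etherification; the 7-OH is a vinylogous acid and free, while the 5-OH is tied up in a hydrogen bond to C4=O and reacts much more slowly.

Step 4
Reactants: 6 7-(benzyloxy)-5-hydroxy-4H-chromen-4-one
Product: 7 7-(benzyloxy)-5-hydroxy-6-iodo-4H-chromen-4-one
Conditions: BnMe3N+ ICl2− (1.05 equiv), CaCO3, CH2Cl2/MeOH (5:2), rt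
Reagents that add atoms: benzyltrimethylammonium dichloroiodate, C[N+](C)(C)Cc1ccccc1.Cl[I-]Cl
Why: Electrophilic aromatic iodination; the chelated 5-OH fixes enol character in the C5–C6 bond, so C6 (ortho to OH and to the benzyloxy group) should be attacked in preference to C8, as is usual for 5-hydroxy-7-alkoxy chromones and flavones with this reagent, and CaCO3 takes up the HCl.

Step 5
Reactants: 7 7-(benzyloxy)-5-hydroxy-6-iodo-4H-chromen-4-one
Product: 8 5,7-bis(benzyloxy)-6-iodo-4H-chromen-4-one
Conditions: BnBr (1.5 equiv), K2CO3 (2.5 equiv), DMF, 60 °C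
Reagents that add atoms: benzyl bromide, BrCc1ccccc1
Why: Williamson etherification of the hindered chelated phenol; dry carbonate is used so that no hydroxide attacks C2 of the chromone.

Step 6
Reactants: 8 5,7-bis(benzyloxy)-6-iodo-4H-chromen-4-one
Product: 9 5,7-bis(benzyloxy)-6-(4,4,5,5-tetramethyl-1,3,2-dioxaborolan-2-yl)-4H-chromen-4-one
Conditions: B2pin2 (1.5 equiv), PdCl2(dppf) (5 mol %), KOAc (3 equiv), 1,4-dioxane, 90 °C
Reagents that add atoms: bis(pinacolato)diboron, CC1(C)OB(OC1(C)C)B1OC(C)(C)C(C)(C)O1
Why: Miyaura borylation; oxidative addition of the aryl iodide to zerovalent palladium is easy, and the weak acetate base drives transmetalation without opening the chromone.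

Step 7
Reactants: 4 5-(benzyloxy)-3-iodo-7-methoxy-2-(4-methoxyphenyl)-4H-chromen-4-one; 9 5,7-bis(benzyloxy)-6-(4,4,5,5-tetramethyl-1,3,2-dioxaborolan-2-yl)-4H-chromen-4-one
Product: 10 5-(benzyloxy)-3-[5,7-bis(benzyloxy)-4-oxo-4H-chromen-6-yl]-7-methoxy-2-(4-methoxyphenyl)-4H-chromen-4-one
Conditions: Pd(OAc)2 (5 mol %), SPhos (10 mol %), K3PO4 (3 equiv), toluene/H2O (10:1), 80 °C
Reagents that add atoms: none
Why: Suzuki–Miyaura coupling; the 3-iodoflavone is a vinylogous acyl iodide that adds quickly to zerovalent palladium, SPhos is suited to di-ortho-alkoxy boronates and tetra-ortho biaryls, and both partners are achiral so base and heat cost nothing.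

Step 8
Reactants: 10 5-(benzyloxy)-3-[5,7-bis(benzyloxy)-4-oxo-4H-chromen-6-yl]-7-methoxy-2-(4-methoxyphenyl)-4H-chromen-4-one; 11 [4-(benzyloxy)phenyl]boronic acid
Product: 12 (2R)-5,7-bis(benzyloxy)-6-[5-(benzyloxy)-7-methoxy-2-(4-methoxyphenyl)-4-oxo-4H-chromen-3-yl]-2-[4-(benzyloxy)phenyl]-2,3-dihydro-4H-chromen-4-one
Conditions: 11 (2.5 equiv), Pd(OCOCF3)2 (10 mol %), (S)-t-BuPyOX (12 mol %), NH4PF6 (30 mol %), H2O (5 equiv), ClCH2CH2Cl, 60 °C
Reagents that add atoms: none
Why: The boronic acid transmetalates to the cationic divalent palladium–pyridine-oxazoline complex, the C2''=C3'' bond of unit 2 inserts into the Pd–aryl bond with aryl going to C2'' and palladium to C3'', and water protonates the resulting palladium enolate to release the ketone, so palladium stays divalent throughout. The closest known reaction type is the enantioselective palladium-catalysed conjugate addition of arylboronic acids to chromones to give flavanones. No ring is closed: ring C of unit 2 is already present in 10 and only loses its C2''=C3'' unsaturation. The C2'' centre is set in the insertion step by the tert-butyl group of the oxazoline, under pure catalyst control because 10 has no stereocentre; the facial sense that (S)-t-BuPyOX shows with cyclic enones corresponds to the 2R product at a chromone, and the (R)-ligand would be used if a model chromone showed the reverse. The step needs chemoselectivity between the two pyranone rings, which the substrate secures because only unit 2 has an unsubstituted C2''–H/C3''–H enone while C2=C3 of unit 1 is tetrasubstituted and flanked by two aryl groups. The bulky C6'' substituent and the biaryl axis are remote from C2'' and should not bias the face. The medium is not basic, so E1cB opening cannot erode the new centre, and water with NH4PF6 favours protonolysis over β-hydride elimination, which would give a flavone and zerovalent palladium.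

Step 9
Reactants: 12 (2R)-5,7-bis(benzyloxy)-6-[5-(benzyloxy)-7-methoxy-2-(4-methoxyphenyl)-4-oxo-4H-chromen-3-yl]-2-[4-(benzyloxy)phenyl]-2,3-dihydro-4H-chromen-4-one
Product: 13 (2R)-5,7-dihydroxy-6-[5-hydroxy-7-methoxy-2-(4-methoxyphenyl)-4-oxo-4H-chromen-3-yl]-2-(4-hydroxyphenyl)-2,3-dihydro-4H-chromen-4-one
Conditions: H2 (1 atm), 10% Pd/C, EtOAc/MeOH (1:1), rt, stopped when debenzylation is complete
Reagents that add atoms: none
Why: Hydrogenolysis of four aryl benzyl ethers under neutral conditions; the tetrasubstituted C2=C3 of the flavone and the aryl ketones should be untouched, the methyl ethers stay, and without acid or base ring C of unit 2 cannot open, so C2'' keeps its R configuration.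

## Compound list

1 | 5-hydroxy-7-methoxy-2-(4-methoxyphenyl)-4H-chromen-4-one | COc1ccc(-c2cc(=O)c3c(O)cc(OC)cc3o2)cc1 | starting material
2 | 5-(benzyloxy)-7-methoxy-2-(4-methoxyphenyl)-4H-chromen-4-one | COc1ccc(-c2cc(=O)c3c(OCc4ccccc4)cc(OC)cc3o2)cc1 | intermediate
3 | [5-(benzyloxy)-7-methoxy-2-(4-methoxyphenyl)-4-oxo-4H-chromen-3-yl]lithium | COc1ccc(-c2oc3cc(OC)cc(OCc4ccccc4)c3c(=O)c2[Li])cc1 | intermediate (not isolated)
4 | 5-(benzyloxy)-3-iodo-7-methoxy-2-(4-methoxyphenyl)-4H-chromen-4-one | COc1ccc(-c2oc3cc(OC)cc(OCc4ccccc4)c3c(=O)c2I)cc1 | intermediate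
5 | 5,7-dihydroxy-4H-chromen-4-one | O=c1ccoc2cc(O)cc(O)c12 | starting material
6 | 7-(benzyloxy)-5-hydroxy-4H-chromen-4-one | O=c1ccoc2cc(OCc3ccccc3)cc(O)c12 | intermediate
7 | 7-(benzyloxy)-5-hydroxy-6-iodo-4H-chromen-4-one | O=c1ccoc2cc(OCc3ccccc3)c(I)c(O)c12 | intermediate
8 | 5,7-bis(benzyloxy)-6-iodo-4H-chromen-4-one | O=c1ccoc2cc(OCc3ccccc3)c(I)c(OCc3ccccc3)c12 | intermediate
9 | 5,7-bis(benzyloxy)-6-(4,4,5,5-tetramethyl-1,3,2-dioxaborolan-2-yl)-4H-chromen-4-one | O=c1ccoc2cc(OCc3ccccc3)c(B3OC(C)(C)C(C)(C)O3)c(OCc3ccccc3)c12 | intermediate
10 | 5-(benzyloxy)-3-[5,7-bis(benzyloxy)-4-oxo-4H-chromen-6-yl]-7-methoxy-2-(4-methoxyphenyl)-4H-chromen-4-one | COc1ccc(-c2oc3cc(OC)cc(OCc4ccccc4)c3c(=O)c2-c2c(OCc3ccccc3)cc3occc(=O)c3c2OCc2ccccc2)cc1 | intermediate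
11 | [4-(benzyloxy)phenyl]boronic acid | OB(O)c1ccc(OCc2ccccc2)cc1 | starting material
12 | (2R)-5,7-bis(benzyloxy)-6-[5-(benzyloxy)-7-methoxy-2-(4-methoxyphenyl)-4-oxo-4H-chromen-3-yl]-2-[4-(benzyloxy)phenyl]-2,3-dihydro-4H-chromen-4-one | COc1ccc(-c2oc3cc(OC)cc(OCc4ccccc4)c3c(=O)c2-c2c(OCc3ccccc3)cc3c(c2OCc2ccccc2)C(=O)C[C@H](c2ccc(OCc4ccccc4)cc2)O3)cc1 | intermediate
13 | (2R)-5,7-dihydroxy-6-[5-hydroxy-7-methoxy-2-(4-methoxyphenyl)-4-oxo-4H-chromen-3-yl]-2-(4-hydroxyphenyl)-2,3-dihydro-4H-chromen-4-one | COc1ccc(-c2oc3cc(OC)cc(O)c3c(=O)c2-c2c(O)cc3c(c2O)C(=O)C[C@H](c2ccc(O)cc2)O3)cc1 | target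

## Step count and least certain steps

Total step count: 9. Longest linear sequence: 7 steps (steps 3 to 9, from 5).

Step 8 (key step). The chromone of unit 2 is electron-rich and carries a peri benzyloxy group, so insertion may be slow. Protodeboronation of 11 and reduction of the catalyst to zerovalent palladium could then outrun product formation, or the facial selectivity could be insufficient. Fallback by resolution in place of asymmetric catalysis, setting out from 10 and returning at 12: 1,4-addition of 4-BnOC6H4MgBr with CuBr·SMe2 (cat.) and Me3SiCl in THF at −78 °C should give the trimethylsilyl enol ether of the racemic adduct F1. Acidic work-up would hydrolyse it to the racemic benzyl-protected flavanone F2. Preparative chromatography on a polysaccharide chiral stationary phase would then separate 12 from its 2S enantiomer F3.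

Step 7. Protodeboronation of the 2,4,6-trioxygenated aryl boronate may be faster than transmetalation, and reductive elimination from a diaryl palladium with four ortho substituents may be slow. Fallback by reversing the roles of the partners, setting out from 2 and 8 and returning at 10 (steps 2 and 6 are then not needed): 2 is lithiated to 3 as in step 2 and transmetalated with ZnCl2 to the flavon-3-ylzinc chloride F4. Negishi coupling of this with the aryl iodide 8 (Pd2(dba)3, RuPhos, THF, 60 °C) should give 10 under anhydrous, base-free conditions in which no electron-rich aryl boron species exists.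

Step 6. Reduction of the aryl palladium iodide (loss of iodine for hydrogen) and slow boryl transfer at a carbon flanked by two benzyloxy groups may lower conversion. Fallback without a boronate, setting out from 8 and returning at 10: direct insertion of zinc (Zn dust, LiCl, THF, 40 °C) should give the chromon-6-ylzinc iodide F5, which is coupled with 4 in a Negishi reaction (Pd2(dba)3, XPhos, THF, 60 °C).

Step 9. Over-reduction is the risk: hydrogenolysis of the benzylic C2''–O1'' bond would open ring C of unit 2, while the hindered 5- and 5''-benzyl ethers may come off slowly, so the window between the two may be narrow. Fallback by deprotecting before the stereocentre exists, setting out from 10 and returning at 13: BCl3 with C6HMe5 in CH2Cl2 at −78 °C should cleave the three benzyl ethers of 10 to give the triphenol bichromone F6 and leave the methyl ethers. The conjugate arylation of step 8 is then run on F6 with 4-hydroxyphenylboronic acid to give 13 directly, with no deprotection after C2'' is set.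

## Further compounds

F1 | step 8 | 5-(benzyloxy)-3-{5,7-bis(benzyloxy)-2-[4-(benzyloxy)phenyl]-4-[(trimethylsilyl)oxy]-2H-chromen-6-yl}-7-methoxy-2-(4-methoxyphenyl)-4H-chromen-4-one (racemic) | COc1ccc(-c2oc3cc(OC)cc(OCc4ccccc4)c3c(=O)c2-c2c(OCc3ccccc3)cc3c(c2OCc2ccccc2)C(O[Si](C)(C)C)=CC(c2ccc(OCc4ccccc4)cc2)O3)cc1
F2 | step 8 | racemic 5,7-bis(benzyloxy)-6-[5-(benzyloxy)-7-methoxy-2-(4-methoxyphenyl)-4-oxo-4H-chromen-3-yl]-2-[4-(benzyloxy)phenyl]-2,3-dihydro-4H-chromen-4-one | COc1ccc(-c2oc3cc(OC)cc(OCc4ccccc4)c3c(=O)c2-c2c(OCc3ccccc3)cc3c(c2OCc2ccccc2)C(=O)CC(c2ccc(OCc4ccccc4)cc2)O3)cc1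
F3 | step 8 | (2S)-5,7-bis(benzyloxy)-6-[5-(benzyloxy)-7-methoxy-2-(4-methoxyphenyl)-4-oxo-4H-chromen-3-yl]-2-[4-(benzyloxy)phenyl]-2,3-dihydro-4H-chromen-4-one | COc1ccc(-c2oc3cc(OC)cc(OCc4ccccc4)c3c(=O)c2-c2c(OCc3ccccc3)cc3c(c2OCc2ccccc2)C(=O)C[C@@H](c2ccc(OCc4ccccc4)cc2)O3)cc1
F4 | step 7 | [5-(benzyloxy)-7-methoxy-2-(4-methoxyphenyl)-4-oxo-4H-chromen-3-yl]zinc chloride | COc1ccc(-c2oc3cc(OC)cc(OCc4ccccc4)c3c(=O)c2[Zn]Cl)cc1
F5 | step 6 | [5,7-bis(benzyloxy)-4-oxo-4H-chromen-6-yl]zinc iodide | O=c1ccoc2cc(OCc3ccccc3)c([Zn]I)c(OCc3ccccc3)c12
F6 | step 9 | 3-(5,7-dihydroxy-4-oxo-4H-chromen-6-yl)-5-hydroxy-7-methoxy-2-(4-methoxyphenyl)-4H-chromen-4-one | COc1ccc(-c2oc3cc(OC)cc(O)c3c(=O)c2-c2c(O)cc3occc(=O)c3c2O)cc1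
A1 | alternative 1 | (2R)-5,7-bis(benzyloxy)-2-[4-(benzyloxy)phenyl]-6-(4,4,5,5-tetramethyl-1,3,2-dioxaborolan-2-yl)-2,3-dihydro-4H-chromen-4-one | O=C1C[C@H](c2ccc(OCc3ccccc3)cc2)Oc2cc(OCc3ccccc3)c(B3OC(C)(C)C(C)(C)O3)c(OCc3ccccc3)c12
A2 | alternative 2 | (2E)-1-{2,4,6-trihydroxy-3-[5-hydroxy-7-methoxy-2-(4-methoxyphenyl)-4-oxo-4H-chromen-3-yl]phenyl}-3-(4-hydroxyphenyl)prop-2-en-1-one | COc1ccc(-c2oc3cc(OC)cc(O)c3c(=O)c2-c2c(O)cc(O)c(C(=O)/C=C/c3ccc(O)cc3)c2O)cc1
A3 | alternative 2 | (2R)-5,7-dihydroxy-8-[5-hydroxy-7-methoxy-2-(4-methoxyphenyl)-4-oxo-4H-chromen-3-yl]-2-(4-hydroxyphenyl)-2,3-dihydro-4H-chromen-4-one | COc1ccc(-c2oc3cc(OC)cc(O)c3c(=O)c2-c2c(O)cc(O)c3c2O[C@@H](c2ccc(O)cc2)CC3=O)cc1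
A4 | alternative 3 | [2,4,6-tris(benzyloxy)phenyl]lead triacetate | CC(=O)O[Pb](OC(C)=O)(OC(C)=O)c1c(OCc2ccccc2)cc(OCc2ccccc2)cc1OCc1ccccc1
A5 | alternative 3 | 1-[2-(benzyloxy)-6-hydroxy-4-methoxyphenyl]-3-(4-methoxyphenyl)propane-1,3-dione | COc1ccc(C(=O)CC(=O)c2c(O)cc(OC)cc2OCc2ccccc2)cc1
A6 | alternative 3 | 5-(benzyloxy)-7-methoxy-2-(4-methoxyphenyl)-3-[2,4,6-tris(benzyloxy)phenyl]-4H-chromen-4-one | COc1ccc(-c2oc3cc(OC)cc(OCc4ccccc4)c3c(=O)c2-c2c(OCc3ccccc3)cc(OCc3ccccc3)cc2OCc2ccccc2)cc1
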